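**Retrosynthetic overview**

1. Target 19 is a spiro[5.5]undecane. Ring A is C1–C6 (C1=O, C2(Me)=C3(OMe), C4Me2, C5=O, spiro C6). Ring B is C6–C11 (cyclohexene, homoprenyl on C8, isopropyl on C11).
2. Ring A is cut at C6–C5 and C4–C3. It is the formal [4+2] adduct of the lithium dienolate of acyl ketene acetal 14 (C6=C1(O)–C2=C3(OMe)2) and dimethylketene 16 (C5=C4); loss of methanol after closure leaves the enol ether at C3 and nowhere else.
3. Enabling feature: in ring A the O=C5–C4Me2 unit is a latent dimethylketene. It sits between C6, which is α to the C1 ketone (donor), and C3, the β-carbon of the C1/C2/C3 vinylogous ester (acceptor at the ketene acetal level). C11 next to C6 steers the spiro centre.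
4. 14 comes from acid 10 and 1,1-dimethoxypropene 12 (C1–C2 bond). Acid 10 (ring B) comes from 3-methylbutanal, methyl (E)-4-oxopent-2-enoate and homoprenyl bromide by enamine Michael addition (sets C11), aldol closure, conjugate reduction/enol triflation and iron-catalysed alkyl coupling.
5. Order of ring formation: ring B first (step 2), ring A last (step 9).

Key step: step 9

Remark: target numbering (C1–C11) is used when ring A is discussed. The centre α to the carbonyl group in 3–14 is drawn trans, but its configuration is immaterial because it is planarised in step 9.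

**Step 1**
Reactants: 1 3-methylbutanal; 2 methyl (E)-4-oxopent-2-enoate
Product: 3 methyl (2R)-2-[(2S)-3-methyl-1-oxobutan-2-yl]-4-oxopentanoate
Conditions: (R)-2-[diphenyl(trimethylsilyloxy)methyl]pyrrolidine (10 mol %), PhCO2H (10 mol %), toluene, 0 °C to rt
Reagents that add atoms: none
Why: Enamine-catalysed Michael addition of an aldehyde to a γ-keto-α,β-unsaturated ester: the ketone is the stronger acceptor, so the (E)-enamine should attack the ester-bearing carbon, and the diphenyl(silyloxy)methyl group of the (R)-catalyst shields one enamine face so that the centre α to the aldehyde (C11 of the target) forms as drawn, the neighbouring centre following from the usual synclinal (syn) transition state.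

**Step 2**
Reactants: 3 methyl (2R)-2-[(2S)-3-methyl-1-oxobutan-2-yl]-4-oxopentanoate
Product: 4 methyl (1R,2R)-5-oxo-2-(propan-2-yl)cyclohex-3-ene-1-carboxylate
Conditions: NaOMe (0.3 equiv), MeOH, 0 °C to rt; AcOH quench
Reagents that add atoms: none
Why: Base-mediated intramolecular aldol condensation, a 6-(enolendo)-exo-trig closure of the methyl ketone enolate onto the aldehyde that is the only ring size open to this 1,5-keto aldehyde; methoxide in methanol cannot change the methyl ester, no stereocentre is formed, and short, cold conditions should keep the isopropyl-bearing centre from epimerising through the dienolate.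

**Step 3**
Reactants: 4 methyl (1R,2R)-5-oxo-2-(propan-2-yl)cyclohex-3-ene-1-carboxylate
Product: 6 methyl (1R,6S)-6-(propan-2-yl)-3-[(trifluoromethanesulfonyl)oxy]cyclohex-3-ene-1-carboxylate, via lithium enolate 5 (not isolated)
Conditions: LiBH(s-Bu)3 (1.05 equiv), THF, −78 °C; then PhNTf2 (1.1 equiv), −78 °C to 0 °C; aq NH4Cl
Reagents that add atoms: N-phenylbis(trifluoromethanesulfonimide), O=S(=O)(N(c1ccccc1)S(=O)(=O)C(F)(F)F)C(F)(F)F
Why: 1,4-Reduction of a β-unsubstituted cyclohexenone by a hindered trialkylborohydride gives the enolate regiospecifically on the side of the former C=C, and O-sulfonylation by the triflimide traps it as the enol triflate; the ester is inert at −78 °C and no stereocentre is formed.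

**Step 4**
Reactants: 6 methyl (1R,6S)-6-(propan-2-yl)-3-[(trifluoromethanesulfonyl)oxy]cyclohex-3-ene-1-carboxylate; 7 5-bromo-2-methylpent-2-ene
Product: 9 methyl (1R,6S)-3-(4-methylpent-3-en-1-yl)-6-(propan-2-yl)cyclohex-3-ene-1-carboxylate, via homoprenylmagnesium bromide 8 (not isolated)
Conditions: 7, Mg, THF, rt; then 6, Fe(acac)3 (5 mol %), THF/NMP, −30 °C
Reagents that add atoms: none
Why: Iron-catalysed Kumada-type cross-coupling of an alkenyl triflate with a primary alkyl Grignard reagent, which should be fast enough at −30 °C to leave the methyl ester untouched and places the homoprenyl group on the carbon that carried the triflate, with the ring double bond held in place.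

**Step 5**
Reactants: 9 methyl (1R,6S)-3-(4-methylpent-3-en-1-yl)-6-(propan-2-yl)cyclohex-3-ene-1-carboxylate
Product: 10 (1R,6S)-3-(4-methylpent-3-en-1-yl)-6-(propan-2-yl)cyclohex-3-ene-1-carboxylic acid
Conditions: LiOH·H2O (3 equiv), THF/MeOH/H2O, 50 °C; then 1 M HCl to pH 3
Reagents that add atoms: lithium hydroxide, [Li+].[OH-]
Why: Ester saponification; the centre α to the carboxyl group may equilibrate (trans is favoured) but is planarised in step 9, and the isopropyl-bearing centre is not affected.

**Step 6**
Reactants: 11 trimethyl orthopropionate (1,1,1-trimethoxypropane)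
Product: 12 1,1-dimethoxyprop-1-ene
Conditions: Me3SiOTf (1.05 equiv), i-Pr2NEt (1.2 equiv), CH2Cl2, −20 °C to rt; distilled from the salt
Reagents that add atoms: none
Why: Me3SiOTf ionises the ortho ester to the dimethoxycarbenium ion and the hindered amine removes the α-proton, the ortho-ester counterpart of the silyl triflate/amine elimination that turns acetals into enol ethers.

**Step 7**
Reactants: 10 (1R,6S)-3-(4-methylpent-3-en-1-yl)-6-(propan-2-yl)cyclohex-3-ene-1-carboxylic acid; 12 1,1-dimethoxyprop-1-ene
Product: 14 3,3-dimethoxy-2-methyl-1-[(1R,6S)-3-(4-methylpent-3-en-1-yl)-6-(propan-2-yl)cyclohex-3-en-1-yl]prop-2-en-1-one, via acid chloride 13 (not isolated)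
Conditions: 1-chloro-N,N,2-trimethylprop-1-en-1-amine (1.1 equiv), CH2Cl2, 0 °C to rt; then 12 (2 equiv), pyridine (1.5 equiv), 0 °C to rt; filtered, chromatographed on Et3N-deactivated silica
Reagents that add atoms: none
Why: Neutral acid chloride formation with the α-chloroenamine, then C-acylation of the ketene acetal at its nucleophilic β-carbon and loss of the α-proton from the dimethoxycarbenium ion to pyridine (the classical acylation of ketene acetals by acid chlorides) should give the acyl ketene acetal; pyridine is too weak a base to dehydrochlorinate 13 and the isopropyl-bearing centre is not involved.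

**Step 8**
Reactants: 15 2-bromo-2-methylpropanoyl bromide
Product: 16 dimethylketene (2-methylprop-1-en-1-one), as a THF solution
Conditions: Zn dust (activated), THF, 0 °C, argon; co-distilled with THF at reduced pressure into a −78 °C trap, used at once
Reagents that add atoms: none
Why: Reductive 1,2-elimination (zinc dehalogenation) of an α-bromoacyl bromide, the standard laboratory preparation of dimethylketene, which is kept under argon because it forms peroxides with air.

**Step 9**
Reactants: 14 3,3-dimethoxy-2-methyl-1-[(1R,6S)-3-(4-methylpent-3-en-1-yl)-6-(propan-2-yl)cyclohex-3-en-1-yl]prop-2-en-1-one; 16 dimethylketene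
Product: 19 (6R,11S)-3-methoxy-2,4,4-trimethyl-8-(4-methylpent-3-en-1-yl)-11-(propan-2-yl)spiro[5.5]undeca-2,8-diene-1,5-dione, via lithium dienolate 17 (not isolated), via C-acylated enolate 18 (not isolated)
Conditions: LiN(i-Pr)2 (1.05 equiv), THF, −78 °C; volatiles including HN(i-Pr)2 removed in vacuo, fresh THF; 16 (1.2 equiv), −78 °C to 0 °C; aq NH4Cl at −40 °C
Reagents that add atoms: none
Why: Proposed new method: LiN(i-Pr)2 removes the only acidic proton of 14, the ring C–H α' to the vinylogous carbonate (kinetic α'-enolisation as with vinylogous esters), and the α'-carbon of dienolate 17 adds to the sp carbon of dimethylketene (C6–C5 bond) to give the isopropylidene enolate 18, whose carbon terminus adds to the dimethoxy-substituted β-carbon of the enone (C4–C3 bond), after which methoxide is lost by E1cB to leave ring A with its methyl enol ether at C3. The closest known reaction types are the C-acylation of hindered lithium ester enolates by dialkylketenes (the ketene pathway of the Claisen self-condensation, which also builds quaternary carbons), the addition–elimination of enolates to α-oxo ketene acetals and dithioacetals, and the stepwise [4+2] annulations of 1,1-dialkoxy-3-oxy-1,3-dienes that end with loss of an alcohol; using the C=C bond of a ketene as the two-carbon partner of such a dienolate is the new element. Ring A closes as a formal [4+2] of the dienolate C6=C1(O)–C2=C3 with the ketene C5=C4, the second bond forming in a 6-(enolendo)-endo-trig Michael addition that has the geometry of the second half of a stepwise Diels–Alder reaction. The spiro centre C6 is set under control of C11: A(1,3) strain with the exocyclic enolate forces the isopropyl group into a pseudoaxial position, so the small linear ketene should enter from the opposite face and place the new C5 carbonyl trans and the resident C1 carbonyl cis to the isopropyl group, as in 19. The step needs C- and not O-acylation at C6 and C- and not O-closure at C3: O-acylation by a ketene gives an ester enolate that can fall back to 17 and the ketene, an O-closed pyranone can be reopened by the liberated methoxide, and only the carbocycle keeps both carbonyl groups, so it should be the thermodynamic sink, while the position of the enol ether is dictated by the oxidation pattern of 14, in which C3 already carries both methoxy groups and C1 the carbonyl. Removal of the amine before the ketene is added, a small excess of ketene and a cold quench should limit amide formation, ketene oligomerisation and retro-Claisen attack of methoxide on the non-enolisable 1,3-dione.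

**Compound list**

1 | 3-methylbutanal | CC(C)CC=O | starting material
2 | methyl (E)-4-oxopent-2-enoate | COC(=O)/C=C/C(C)=O | starting material
3 | methyl (2R)-2-[(2S)-3-methyl-1-oxobutan-2-yl]-4-oxopentanoate | O=C[C@@H](C(C)C)[C@H](C(=O)OC)CC(C)=O | intermediate
4 | methyl (1R,2R)-5-oxo-2-(propan-2-yl)cyclohex-3-ene-1-carboxylate | O=C1C=C[C@@H](C(C)C)[C@H](C(=O)OC)C1 | intermediate
5 | lithium (4S,5R)-5-(methoxycarbonyl)-4-(propan-2-yl)cyclohex-1-en-1-olate | [Li+].[O-]C1=CC[C@@H](C(C)C)[C@H](C(=O)OC)C1 | intermediate (not isolated)
6 | methyl (1R,6S)-6-(propan-2-yl)-3-[(trifluoromethanesulfonyl)oxy]cyclohex-3-ene-1-carboxylate | O=S(=O)(OC1=CC[C@@H](C(C)C)[C@H](C(=O)OC)C1)C(F)(F)F | intermediate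
7 | 5-bromo-2-methylpent-2-ene | CC(C)=CCCBr | starting material
8 | (4-methylpent-3-en-1-yl)magnesium bromide | CC(C)=CCC[Mg]Br | intermediate (not isolated)
9 | methyl (1R,6S)-3-(4-methylpent-3-en-1-yl)-6-(propan-2-yl)cyclohex-3-ene-1-carboxylate | COC(=O)[C@@H]1CC(CCC=C(C)C)=CC[C@H]1C(C)C | intermediate
10 | (1R,6S)-3-(4-methylpent-3-en-1-yl)-6-(propan-2-yl)cyclohex-3-ene-1-carboxylic acid | OC(=O)[C@@H]1CC(CCC=C(C)C)=CC[C@H]1C(C)C | intermediate
11 | trimethyl orthopropionate (1,1,1-trimethoxypropane) | CCC(OC)(OC)OC | starting material
12 | 1,1-dimethoxyprop-1-ene | CC=C(OC)OC | intermediate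
13 | (1R,6S)-3-(4-methylpent-3-en-1-yl)-6-(propan-2-yl)cyclohex-3-ene-1-carbonyl chloride | ClC(=O)[C@@H]1CC(CCC=C(C)C)=CC[C@H]1C(C)C | intermediate (not isolated)
14 | 3,3-dimethoxy-2-methyl-1-[(1R,6S)-3-(4-methylpent-3-en-1-yl)-6-(propan-2-yl)cyclohex-3-en-1-yl]prop-2-en-1-one | COC(OC)=C(C)C(=O)[C@@H]1CC(CCC=C(C)C)=CC[C@H]1C(C)C | intermediate
15 | 2-bromo-2-methylpropanoyl bromide | CC(C)(Br)C(=O)Br | starting material
16 | dimethylketene (2-methylprop-1-en-1-one) | CC(C)=C=O | intermediate
17 | lithium 3,3-dimethoxy-2-methyl-1-[(6S)-3-(4-methylpent-3-en-1-yl)-6-(propan-2-yl)cyclohex-3-en-1-ylidene]prop-2-en-1-olate | [Li+].[O-]C(C(C)=C(OC)OC)=C1CC(CCC=C(C)C)=CC[C@H]1C(C)C | intermediate (not isolated)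
18 | lithium 1-[(1S,6S)-1-(3,3-dimethoxy-2-methylprop-2-enoyl)-3-(4-methylpent-3-en-1-yl)-6-(propan-2-yl)cyclohex-3-en-1-yl]-2-methylprop-1-en-1-olate | COC(OC)=C(C)C(=O)[C@@]1(C([O-])=C(C)C)CC(CCC=C(C)C)=CC[C@H]1C(C)C.[Li+] | intermediate (not isolated)
19 | (6R,11S)-3-methoxy-2,4,4-trimethyl-8-(4-methylpent-3-en-1-yl)-11-(propan-2-yl)spiro[5.5]undeca-2,8-diene-1,5-dione | COC1=C(C)C(=O)[C@]2(CC(CCC=C(C)C)=CC[C@H]2C(C)C)C(=O)C1(C)C | target

**Step count and risks**

Total step count: 9. Longest linear sequence: 7 steps (1, 2, 3, 4, 5, 7, 9); steps 6 and 8 prepare the two small partners.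

Steps most likely to fail:

Step 9 (Proposed new method). What may go wrong: O-acylation of the dienolate that does not revert, O- instead of C-closure onto C3, oligomerisation of the ketene, or cleavage of the product by the liberated methoxide. The fallback uses known chemistry, sets out from ester 9 and comes back at 19. The lithium enolate of 9 (LiN(i-Pr)2, THF, −78 °C) is C-acylated with 2-methylpropanoyl chloride, anti to the isopropyl group for the same reason as in step 9, to give the β-keto ester F1. Its only enolisable position is deprotonated (LiN(i-Pr)2, −78 °C) and added to propanal to give the aldol F2. Dess–Martin oxidation turns F2 into the diketo ester F3. LiN(SiMe3)2 (2.2 equiv, THF, −78 °C to 0 °C) then brings about a Dieckmann condensation of the ethyl ketone onto the methyl ester and should give the trione F4 as its stabilised enolate. O-Methylation (Me2SO4, K2CO3, acetone) should give 19 together with the regioisomeric enol ether F5, which has to be separated and can be hydrolysed back to F4. This route gives up the built-in control over the position of the enol ether.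

Step 7. What may go wrong: demethylation of the dimethoxycarbenium intermediate by chloride (a β-keto ester instead of the ketene acetal), hydrolysis of 14 during purification, or dehydrochlorination of 13. The fallback sets out from acid 10 and comes back at 14; it builds the ketene acetal carbon onto a ketone instead of acylating a ketene acetal, so 12 is no longer needed. Acid 10 with EtLi (2.2 equiv, Et2O, 0 °C) should give the ethyl ketone F6. Kinetic enolisation on the ethyl side and silylation (LiN(i-Pr)2, Me3SiCl, THF, −78 °C) give the silyl enol ether F7. Mukaiyama-type addition of F7 to the trimethoxycarbenium ion made from C(OMe)4 and Me3SiOTf (CH2Cl2, −78 °C) gives the β-keto ortho ester F8. Methanol is then eliminated from F8 (Me3SiOTf, i-Pr2NEt, or DBU) to give 14.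

Step 3. What may go wrong: 1,2-reduction of the enone, or proton transfer that scrambles the enolate before it is trapped. The fallback sets out from enone 4 and comes back at triflate 6. Catalytic 1,4-hydrosilylation (Et3SiH, RhCl(PPh3)3 1 mol %, toluene, 50 °C) gives the isolable triethylsilyl enol ether F9, in which the position of the double bond is defined. CsF and N-phenylbis(trifluoromethanesulfonimide) (DME, rt) then convert F9 into 6 without a free hydride or a strong base.

**Further compounds**

F1 | step 9 | methyl (1S,6S)-3-(4-methylpent-3-en-1-yl)-1-(2-methylpropanoyl)-6-(propan-2-yl)cyclohex-3-ene-1-carboxylate | COC(=O)[C@]1(CC(CCC=C(C)C)=CC[C@H]1C(C)C)C(=O)C(C)C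
F2 | step 9 | methyl (1S,6S)-1-(3-hydroxy-2,2-dimethylpentanoyl)-3-(4-methylpent-3-en-1-yl)-6-(propan-2-yl)cyclohex-3-ene-1-carboxylate (carbinol epimers) | COC(=O)[C@]1(CC(CCC=C(C)C)=CC[C@H]1C(C)C)C(=O)C(C)(C)C(O)CC
F3 | step 9 | methyl (1S,6S)-1-(2,2-dimethyl-3-oxopentanoyl)-3-(4-methylpent-3-en-1-yl)-6-(propan-2-yl)cyclohex-3-ene-1-carboxylate | COC(=O)[C@]1(CC(CCC=C(C)C)=CC[C@H]1C(C)C)C(=O)C(C)(C)C(=O)CC
F4 | step 9 | (6R,11S)-2,4,4-trimethyl-8-(4-methylpent-3-en-1-yl)-11-(propan-2-yl)spiro[5.5]undec-8-ene-1,3,5-trione (drawn as the triketo tautomer) | CC1C(=O)[C@]2(CC(CCC=C(C)C)=CC[C@H]2C(C)C)C(=O)C(C)(C)C1=O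
F5 | step 9 | (6R,11S)-5-methoxy-2,2,4-trimethyl-8-(4-methylpent-3-en-1-yl)-11-(propan-2-yl)spiro[5.5]undeca-4,8-diene-1,3-dione | COC1=C(C)C(=O)C(C)(C)C(=O)[C@@]12CC(CCC=C(C)C)=CC[C@H]2C(C)C
F6 | step 7 | 1-[(1R,6S)-3-(4-methylpent-3-en-1-yl)-6-(propan-2-yl)cyclohex-3-en-1-yl]propan-1-one | CCC(=O)[C@@H]1CC(CCC=C(C)C)=CC[C@H]1C(C)C
F7 | step 7 | trimethyl({1-[(1R,6S)-3-(4-methylpent-3-en-1-yl)-6-(propan-2-yl)cyclohex-3-en-1-yl]prop-1-en-1-yl}oxy)silane | CC=C(O[Si](C)(C)C)[C@@H]1CC(CCC=C(C)C)=CC[C@H]1C(C)C
F8 | step 7 | 3,3,3-trimethoxy-2-methyl-1-[(1R,6S)-3-(4-methylpent-3-en-1-yl)-6-(propan-2-yl)cyclohex-3-en-1-yl]propan-1-one (epimers at C2) | COC(OC)(OC)C(C)C(=O)[C@@H]1CC(CCC=C(C)C)=CC[C@H]1C(C)C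
F9 | step 3 | methyl (1R,6S)-6-(propan-2-yl)-3-[(triethylsilyl)oxy]cyclohex-3-ene-1-carboxylate | CC[Si](CC)(CC)OC1=CC[C@@H](C(C)C)[C@H](C(=O)OC)C1
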